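A direct plan would condense 4-hydroxy-1-methylquinolin-2(1H)-one with prenal to the 2H-pyran A1 (N-methylflindersine) and dimerise A1 with a chiral acid in one flask. The allylic C–O bond would ionise, the cation would unite Diels–Alder-fashion with its dienol to the all-trans cyclohexene bis(quinolinol) A2, and two hydroalkoxylations through monopyran A3 would finish the target. Its weakest operations would be:
- the cationic dimerisation, because both ring C–C bonds, the head-to-tail regiochemistry and three contiguous stereocentres would come from one ion-pair event with nothing in the substrate to steer it;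
- the first ether closure, because it would fix the absolute configuration only by choosing between two equivalent quinolinol OH groups on an otherwise Cs-symmetric core, a choice left to a counter-anion;
- the final bridging etherification, because it would be a reversible strong-acid step on the most precious material, where tertiary cations can re-open either ether, exchange the roles of the two quinolinones (racemisation) or leak to isomeric dimers.

**Plan of the new route**
- Core numbering (p-menthane): C1′ = C(CH3)–O; C2′ and C6′ = CH2; C3′ = CH bearing quinolinone B (its O on C1′, bridged ring B); C4′ = CH bearing C8′(CH3)2; C5′ = CH bearing quinolinone A (its O on C8′, fused ring A); target = 1′S,3′R,4′R,5′S.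
- Cuts: C5′–C4′ and O–C8′ (intramolecular hetero-Diels–Alder) together with C5′=C3 of quinolinone A (Knoevenagel); then O–C1′ and C6′–C5′ (oxypalladation/carbonylation), C1′=C6′ (methylenation) and C3′–C3 of quinolinone B (Michael addition).
- Ring order: ring B first, on a monocyclic pyranoquinolinone; the carbocycle and ring A arise together in the last step.
- Enabling feature: ring A (O–C8′–C4′–C5′ plus C3=C4 of quinolinone A) is the [4+2] retron of a 3-alkylidenequinoline-2,4-dione and a trisubstituted alkene. The chain C5′–C6′–C1′–C2′–C3′–C4′=C8′ is citronellal-like, and its C1′ and C3′ are already tied through ring B, which holds the aldehyde arm and the alkene arm 1,3-diaxial.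
- The two quinolinones enter in different steps with different roles, so nothing symmetric has to be desymmetrised, no C–C bond is made through a cation, and the last step is a neutral pericyclic closure; C3′ and C1′ are each set by a catalyst, C4′ and C5′ by the substrate in one event.

Key step: step 5

Assumption: the (R,R)-diamine of step 1 and the (S,S)-ligand of step 3 are taken to give the configurations drawn; if either induces the opposite sense, its enantiomer is used.

Step 1
Reactants: 1 4-hydroxy-1-methylquinolin-2(1H)-one; 2 (3E)-6-methylhepta-3,5-dien-2-one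
Product: 3 4-hydroxy-1-methyl-3-[(4R)-6-methyl-2-oxohept-5-en-4-yl]quinolin-2(1H)-one (ring-chain tautomeric with its cyclic hemiketals)
Conditions: (R,R)-1,2-diphenylethane-1,2-diamine (10 mol %), AcOH, THF, rt; one recrystallisation
Reagents that add atoms: none
Why: Iminium-catalysed Michael addition of the vinylogous acid (warfarin-type), in which the primary amine activates 2 as its iminium ion and directs C3 of 1 to one face of the β-carbon, setting C3′; 1,6-addition is blocked by the gem-dimethyl terminus.

Step 2
Reactants: 3 4-hydroxy-1-methyl-3-[(4R)-6-methyl-2-oxohept-5-en-4-yl]quinolin-2(1H)-one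
Product: 4 3-[(4R)-2,6-dimethylhepta-1,5-dien-4-yl]-4-hydroxy-1-methylquinolin-2(1H)-one
Conditions: Ph3PCH3Br (3 equiv), KOtBu (2.9 equiv), THF, 0 °C → rt
Reagents that add atoms: methyltriphenylphosphonium bromide C[P+](c1ccccc1)(c1ccccc1)c1ccccc1.[Br-]
Why: Wittig methylenation, in which the first equivalent of ylide deprotonates the vinylogous acid and opens the hemiketal to the keto enolate that is then olefinated; the enolate is too poor a leaving group for retro-Michael loss of C3′, and no stereocentre is formed.

Step 3
Reactants: 4 3-[(4R)-2,6-dimethylhepta-1,5-dien-4-yl]-4-hydroxy-1-methylquinolin-2(1H)-one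
Product: 5 methyl 2-[(2S,4R)-2,6-dimethyl-4-(2-methylprop-1-en-1-yl)-5-oxo-3,4,5,6-tetrahydro-2H-pyrano[3,2-c]quinolin-2-yl]acetate
Conditions: Pd(OCOCF3)2 (10 mol %), (S,S)-Bn-BOXAX (20 mol %), p-benzoquinone (4 equiv), CO (1 atm), MeOH, rt
Reagents that add atoms: carbon monoxide [C-]#[O+]; methanol CO
Why: Proposed new method: the enol oxygen should bind divalent palladium and add syn across the coordinated terminal 1,1-disubstituted alkene (6-exo), giving a neopentyl-type σ-alkylpalladium without β-hydrogen that inserts CO and is methanolysed, zerovalent palladium being reoxidised by benzoquinone; the chiral bis(oxazoline) ligand selects the alkene face and so sets C1′ (C-2 of 5) with the acetate arm cis to the alkenyl group, and the more hindered trisubstituted alkene should bind palladium less well; the closest known reaction types are the enantioselective domino Wacker/carbonylation/methoxylation of 2-(3-methylbut-3-enyl)phenols to 2-methylchroman-2-ylacetates and the racemic Pd-catalysed oxidative cyclisation of 3-alkenyl-4-hydroxyquinolinones.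

Step 4
Reactants: 5 methyl 2-[(2S,4R)-2,6-dimethyl-4-(2-methylprop-1-en-1-yl)-5-oxo-3,4,5,6-tetrahydro-2H-pyrano[3,2-c]quinolin-2-yl]acetate
Product: 6 2-[(2S,4R)-2,6-dimethyl-4-(2-methylprop-1-en-1-yl)-5-oxo-3,4,5,6-tetrahydro-2H-pyrano[3,2-c]quinolin-2-yl]acetaldehyde
Conditions: (i-Bu)2AlH (1.2 equiv), CH2Cl2, −78 °C; aq. potassium sodium tartrate
Reagents that add atoms: none
Why: Partial ester reduction through the aluminium hemiacetal, which is stable at −78 °C and collapses to the aldehyde on work-up; the vinylogous-carbamate lactam and both stereocentres are untouched.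

Step 5
Reactants: 6 2-[(2S,4R)-2,6-dimethyl-4-(2-methylprop-1-en-1-yl)-5-oxo-3,4,5,6-tetrahydro-2H-pyrano[3,2-c]quinolin-2-yl]acetaldehyde; 1 4-hydroxy-1-methylquinolin-2(1H)-one
Product: 8 paraensidimerin C, via alkylidenequinolinedione 7 (not isolated)
Conditions: 1 (1.1 equiv), ethylenediammonium diacetate (10 mol %), MeCN, rt → 50 °C, 6 added slowly
Reagents that add atoms: none
Why: Domino Knoevenagel/intramolecular hetero-Diels–Alder reaction, the type known for citronellal with 4-hydroxyquinolin-2-ones and 4-hydroxycoumarins: the buffer condenses the unbranched CH2CHO arm of 6 with C3 of 1 to alkylidenedione 7, whose 1-oxadiene (O=C4–C3=C5′) adds with inverse electron demand across the C4′=C8′ alkene, carbon to the less substituted C4′ and oxygen to the tertiary C8′. The carbocycle closes by the C5′–C4′ bond between the two arms that ring B holds 1,3-diaxial (this creates the 2-oxabicyclo[3.3.1]nonane), and ring A closes by the O–C8′ bond of the same [4+2] event, fused to the new carbocycle. C4′ is controlled by allylic 1,3-strain: the (Z)-methyl group keeps C3′–H in the alkene plane and C8′ away from the lactam carbonyl of quinolinone B, so the tethered heterodiene should reach only the alkene face on the side of C2′, which places C8′ trans to quinolinone B. C5′ follows from the exo-(E)-anti transition state with the tether outside the heterodiene, giving the trans ring fusion (H-4′ and H-5′ anti) through a boat-like carbocycle; the cis-fused alternative would need C8′ axial on a chair, syn to the axial hydrogens on C2′ and C6′. The step needs the ketone C4=O rather than the amide C2=O as heterodiene terminus, which amide resonance should favour, and it needs condensation and cycloaddition to outrun β-elimination of the ring-B oxygen from C1′, for which the weakly acidic buffer, the unhindered aldehyde and the pre-organisation (quaternary C1′, alkenyl group at C3′ held pseudo-axial by the neighbouring lactam carbonyl) are chosen. C1′ and C3′ are not touched, so 8 should form as the single enantiomer.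

## Compound list

1 | 4-hydroxy-1-methylquinolin-2(1H)-one | Cn1c(=O)cc(O)c2ccccc21 | starting material
2 | (3E)-6-methylhepta-3,5-dien-2-one | CC(=O)/C=C/C=C(C)C | starting material
3 | 4-hydroxy-1-methyl-3-[(4R)-6-methyl-2-oxohept-5-en-4-yl]quinolin-2(1H)-one (open form; equilibrates with its cyclic hemiketals) | CC(=O)C[C@H](C=C(C)C)c1c(O)c2ccccc2n(C)c1=O | intermediate
4 | 3-[(4R)-2,6-dimethylhepta-1,5-dien-4-yl]-4-hydroxy-1-methylquinolin-2(1H)-one | C=C(C)C[C@H](C=C(C)C)c1c(O)c2ccccc2n(C)c1=O | intermediate
5 | methyl 2-[(2S,4R)-2,6-dimethyl-4-(2-methylprop-1-en-1-yl)-5-oxo-3,4,5,6-tetrahydro-2H-pyrano[3,2-c]quinolin-2-yl]acetate (acetate arm cis to the alkenyl group) | COC(=O)C[C@]1(C)C[C@H](C=C(C)C)c2c(O1)c1ccccc1n(C)c2=O | intermediate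
6 | 2-[(2S,4R)-2,6-dimethyl-4-(2-methylprop-1-en-1-yl)-5-oxo-3,4,5,6-tetrahydro-2H-pyrano[3,2-c]quinolin-2-yl]acetaldehyde | O=CC[C@]1(C)C[C@H](C=C(C)C)c2c(O1)c1ccccc1n(C)c2=O | intermediate
7 | (3Z)-3-{2-[(2R,4R)-2,6-dimethyl-4-(2-methylprop-1-en-1-yl)-5-oxo-3,4,5,6-tetrahydro-2H-pyrano[3,2-c]quinolin-2-yl]ethylidene}-1-methylquinoline-2,4(1H,3H)-dione (same spatial arrangement at C-2 as in 6; the descriptor changes by the priority rules; side chain cis to the amide carbonyl) | O=C1c2ccccc2N(C)C(=O)/C1=C\C[C@]1(C)C[C@H](C=C(C)C)c2c(O1)c1ccccc1n(C)c2=O | intermediate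
8 | paraensidimerin C (core numbering 1′S,3′R,4′R,5′S; ring A trans-fused, ring B bridging C1′ and C3′) | Cn1c(=O)c2c(c3ccccc31)OC(C)(C)[C@@H]1[C@@H]2C[C@]2(C)C[C@H]1c1c(c3ccccc3n(C)c1=O)O2 | target

**Step count and risks**

Total step count: 5. Longest linear sequence: 5 steps (2 → 3 → 4 → 5 → 6 → 8; 1 enters in steps 1 and 5).

Steps most likely to fail:

1. Step 3 (proposed method). The oxypalladation may close onto the trisubstituted alkene instead, or the ligand and the existing C3′ centre may be mismatched, giving poor face selectivity at C1′. The fallback sets out from 3 and uses known reactions under thermodynamic control. Horner–Wadsworth–Emmons olefination with trimethyl phosphonoacetate (NaH, THF) should give methyl (2E,5R)-5-(4-hydroxy-1-methyl-2-oxo-1,2-dihydroquinolin-3-yl)-3,7-dimethylocta-2,6-dienoate F1 (its 2Z isomer serves equally). Intramolecular oxa-Michael addition (DBU, MeCN) should then close ring B to 5 together with its C-2 epimer, methyl 2-[(2R,4R)-2,6-dimethyl-4-(2-methylprop-1-en-1-yl)-5-oxo-3,4,5,6-tetrahydro-2H-pyrano[3,2-c]quinolin-2-yl]acetate F2. The epimers are separated by chromatography and F2 is returned to the DBU equilibration; the route is rejoined at 5.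

2. Step 5 (key step). Aldehyde 6 may lose the ring-B oxygen by β-elimination (retro-oxa-Michael) under the amine buffer before it condenses, the freed enal then being diverted into a 2H-pyran with 1. The fallback sets out from 5 and never forms the free aldehyde. Hydrolysis with Me3SnOH (1,2-dichloroethane, 80 °C) should give 2-[(2S,4R)-2,6-dimethyl-4-(2-methylprop-1-en-1-yl)-5-oxo-3,4,5,6-tetrahydro-2H-pyrano[3,2-c]quinolin-2-yl]acetic acid F3. C-Acylation of 1 with F3 (DCC, DMAP; O-acylation followed by 1,3-acyl shift) should give 3-{[(2S,4R)-2,6-dimethyl-4-(2-methylprop-1-en-1-yl)-5-oxo-3,4,5,6-tetrahydro-2H-pyrano[3,2-c]quinolin-2-yl]acetyl}-4-hydroxy-1-methylquinolin-2(1H)-one F4. Reduction with NaBH4 (MeOH, 0 °C, acetone quench) should give 4-hydroxy-3-{1-hydroxy-2-[(2S,4R)-2,6-dimethyl-4-(2-methylprop-1-en-1-yl)-5-oxo-3,4,5,6-tetrahydro-2H-pyrano[3,2-c]quinolin-2-yl]ethyl}-1-methylquinolin-2(1H)-one F5. Warming F5 with AcOH in toluene should dehydrate it to 7 under amine-free conditions; the route is rejoined at 7, which cyclises to 8.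

3. Step 1. Face discrimination at the β-carbon of the dienone may be poor, or the ee may not be upgradable by crystallisation. The fallback sets out from 1 and 2 and replaces asymmetric catalysis by resolution. Uncatalysed addition with Et3N in refluxing MeOH should give 3 together with its enantiomer, 4-hydroxy-1-methyl-3-[(4S)-6-methyl-2-oxohept-5-en-4-yl]quinolin-2(1H)-one F6. The two are separated by preparative chromatography on a chiral stationary phase (amylose tris(3,5-dimethylphenylcarbamate)); the route is rejoined at 3.

## Further compounds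

F1 | step 3 | methyl (2E,5R)-5-(4-hydroxy-1-methyl-2-oxo-1,2-dihydroquinolin-3-yl)-3,7-dimethylocta-2,6-dienoate | COC(=O)/C=C(\C)C[C@H](C=C(C)C)c1c(O)c2ccccc2n(C)c1=O
F2 | step 3 | methyl 2-[(2R,4R)-2,6-dimethyl-4-(2-methylprop-1-en-1-yl)-5-oxo-3,4,5,6-tetrahydro-2H-pyrano[3,2-c]quinolin-2-yl]acetate | COC(=O)C[C@@]1(C)C[C@H](C=C(C)C)c2c(O1)c1ccccc1n(C)c2=O
F3 | step 5 | 2-[(2S,4R)-2,6-dimethyl-4-(2-methylprop-1-en-1-yl)-5-oxo-3,4,5,6-tetrahydro-2H-pyrano[3,2-c]quinolin-2-yl]acetic acid | OC(=O)C[C@]1(C)C[C@H](C=C(C)C)c2c(O1)c1ccccc1n(C)c2=O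
F4 | step 5 | 3-{[(2S,4R)-2,6-dimethyl-4-(2-methylprop-1-en-1-yl)-5-oxo-3,4,5,6-tetrahydro-2H-pyrano[3,2-c]quinolin-2-yl]acetyl}-4-hydroxy-1-methylquinolin-2(1H)-one | Cn1c(=O)c(C(=O)C[C@]2(C)C[C@H](C=C(C)C)c3c(O2)c2ccccc2n(C)c3=O)c(O)c2ccccc21
F5 | step 5 | 4-hydroxy-3-{1-hydroxy-2-[(2S,4R)-2,6-dimethyl-4-(2-methylprop-1-en-1-yl)-5-oxo-3,4,5,6-tetrahydro-2H-pyrano[3,2-c]quinolin-2-yl]ethyl}-1-methylquinolin-2(1H)-one (either carbinol epimer) | Cn1c(=O)c(C(O)C[C@]2(C)C[C@H](C=C(C)C)c3c(O2)c2ccccc2n(C)c3=O)c(O)c2ccccc21
F6 | step 1 | 4-hydroxy-1-methyl-3-[(4S)-6-methyl-2-oxohept-5-en-4-yl]quinolin-2(1H)-one | CC(=O)C[C@@H](C=C(C)C)c1c(O)c2ccccc2n(C)c1=O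
A1 | direct plan | N-methylflindersine (2,2,6-trimethyl-2,6-dihydro-5H-pyrano[3,2-c]quinolin-5-one) | CC1(C)C=Cc2c(O1)c1ccccc1n(C)c2=O
A2 | direct plan | 3,3′-[5-methyl-2-(prop-1-en-2-yl)cyclohex-4-ene-1,3-diyl]bis(4-hydroxy-1-methylquinolin-2(1H)-one), 1,2-trans-2,3-trans | CC(=C)[C@@H]1[C@H](CC(C)=C[C@H]1c1c(O)c2ccccc2n(C)c1=O)c1c(O)c2ccccc2n(C)c1=O
A3 | direct plan | monopyran: trans-fused 2,2-dimethyl-dihydropyrano[3,2-c]quinolin-5-one on the methylcyclohexene, with a free 4-hydroxy-1-methylquinolin-2-one on the allylic ring carbon | Cn1c(=O)c2c(c3ccccc31)OC(C)(C)[C@@H]1[C@@H]2CC(C)=C[C@H]1c1c(O)c2ccccc2n(C)c1=O
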